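Ring A is the arene that carries the enal, ring B the central arene, ring C the catechol; C7'/C8' are the aryl-bearing and hydroxymethyl-bearing carbons of the dioxane on ring A, C7''/C8'' those of the dioxane on ring B.
Cuts, in retrosynthetic order: the catechol O-allyl and primary O-trityl groups, the enal C=C (Wittig), ring B O–C8'' (aryl C–O coupling), ring B O–C7'' (epoxide opening), ring A O–C7' (quinone methide closure), ring A O–C8' (SNAr) and the ring B–C7' bond (Grignard opening of a glycidyl ether).
Forward: ring B is joined to the three-carbon chain, ring A is attached as an aryl ether, the trans dioxane is closed by oxidation, ring B is brominated, the cis dioxane is closed in two C–O steps, then the enal is installed and the protecting groups are removed.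
Feature behind the key step: C7' is benzylic to ring B and para to the ring B oxygen, which is a free phenol at that stage, so the C7' methylene can be oxidised to a para-quinone methide that the ring A phenol closes to O–C7'.
Stereochemistry: C8' is bought with (R)-trityl glycidyl ether and directs C7' trans; C7''/C8'' come from a Sharpless epoxidation with L-(+)-diethyl tartrate, with inversion at C7'' in the epoxide opening and retention at C8'' in the copper-mediated closure giving the cis dioxane.

Key step: step 5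

Assumption: compounds 1, 3, 4 and 12 are taken as commercial; both primary oxygens are carried as trityl ethers because a silyl group next to a secondary alkoxide (steps 3 and 12) would migrate between the two oxygens.

Step 1
Reactants: 1 4-fluoro-3-hydroxybenzaldehyde
Product: 2 3-(allyloxy)-4-fluorobenzaldehyde
Conditions: allyl bromide, K2CO3, DMF, rt
Reagents that add atoms: allyl bromide, C=CCBr
Why: Williamson ether synthesis; the phenoxide of 1 is O-alkylated by the allylic bromide under conditions too mild for fluoride displacement.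

Step 2
Reactants: 3 1-(allyloxy)-4-bromobenzene; 4 (R)-trityl glycidyl ether
Product: 6 (2R)-1-[4-(allyloxy)phenyl]-3-(trityloxy)propan-2-ol, via 4-allyloxyphenylmagnesium bromide 5 (not isolated)
Conditions: Mg, THF, 40 °C; then CuI (10 mol%), 4, THF, −30 to 0 °C
Reagents that add atoms: none
Why: Copper-catalysed Grignard opening of a monosubstituted epoxide occurs by SN2 at the unsubstituted carbon, so the glycidol centre passes unchanged into 6 as the future C8', and at −30 °C the aryl allyl ether should not be attacked.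

Step 3
Reactants: 6 (2R)-alcohol; 2 3-(allyloxy)-4-fluorobenzaldehyde
Product: 7 3-(allyloxy)-4-{[(2R)-1-[4-(allyloxy)phenyl]-3-(trityloxy)propan-2-yl]oxy}benzaldehyde
Conditions: NaH, DMF, 0 °C to rt
Reagents that add atoms: none
Why: Nucleophilic aromatic substitution (addition–elimination) of the secondary alkoxide at the C–F carbon para to the formyl group forms the ring A ether without breaking the carbinol C–O bond, so the configuration is retained, and a trityl ether cannot migrate to the neighbouring alkoxide.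

Step 4
Reactants: 7 bis-allyl aryl ether
Product: 8 3-hydroxy-4-{[(2R)-1-(4-hydroxyphenyl)-3-(trityloxy)propan-2-yl]oxy}benzaldehyde
Conditions: Pd(PPh3)4 (5 mol%), morpholine, THF, rt
Reagents that add atoms: none
Why: Tsuji–Trost-type deallylation; zerovalent palladium ionises both aryl allyl ethers to π-allyl complexes that morpholine captures, leaving the trityl ether, the aldehyde and the stereocentre alone.

Step 5
Reactants: 8 diphenol aryl ether
Product: 10 (2S,3S)-3-(4-hydroxyphenyl)-2-[(trityloxy)methyl]-2,3-dihydro-1,4-benzodioxine-6-carbaldehyde (trans), via para-quinone methide 9 (not isolated)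
Conditions: DDQ (1.05 equiv, slow addition), 1,4-dioxane, rt, 0.01 M
Reagents that add atoms: none
Why: DDQ removes a hydride equivalent from the benzylic CH2 of the 4-hydroxybenzyl group (C7'), giving para-quinone methide 9 and the hydroquinone of DDQ, and the ring A phenol, held in reach by the C8' aryl ether, then adds to the exocyclic C7' in an oxa-1,6-addition that restores the ring B phenol. The closest known reaction type is the DDQ-mediated oxidative cyclisation of 2-hydroxy-1,3-diarylpropanes bearing a 4-hydroxyphenyl group to flavans, together with the quinone methide ring closure that ends oxidative-coupling routes to benzodioxane neolignans. The 1,4-dioxane closes in the 6-exo-trig mode, the exocyclic C7'=C bond of 9 lying outside the new ring. The new centre C7' is controlled by C8': in a half-chair transition state the trityloxymethyl group sits pseudo-equatorial and the aryl group ends up trans to it, and because the free para-phenol allows reopening to 9 the addition is reversible and should settle on the more stable trans (2S,3S) isomer. The step needs oxidation of ring B in preference to ring A, which the formyl group secures by making the ring A phenol electron-poor (ring A also has no para alkyl group from which a quinone methide could form), and it needs capture of 9 before tautomerisation to the aryl enol ether would erase C8', which the intramolecular six-membered closure at high dilution with one equivalent of oxidant should secure.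

Step 6
Reactants: 10 trans-benzodioxane phenol
Product: 11 (2S,3S)-3-(3-bromo-4-hydroxyphenyl)-2-[(trityloxy)methyl]-2,3-dihydro-1,4-benzodioxine-6-carbaldehyde
Conditions: NBS (1.0 equiv), MeCN, −20 to 0 °C, dark
Reagents that add atoms: N-bromosuccinimide, O=C1CCC(=O)N1Br
Why: Electrophilic aromatic bromination goes ortho to the free ring B phenol because its para position is blocked, while ring A is deactivated by the formyl group and one equivalent of reagent at low temperature should stop at the monobromide.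

Step 7
Reactants: 12 ethyl caffeate
Product: 13 ethyl (E)-3-[3,4-bis(allyloxy)phenyl]prop-2-enoate
Conditions: allyl bromide, K2CO3, DMF, rt
Reagents that add atoms: allyl bromide, C=CCBr
Why: Williamson ether synthesis on both catechol oxygens; allyl ethers survive base, copper catalysis and mild acid and can be removed at the end under neutral conditions.

Step 8
Reactants: 13 bis-allyl cinnamate
Product: 14 (E)-3-[3,4-bis(allyloxy)phenyl]prop-2-en-1-ol
Conditions: iBu2AlH (2.5 equiv), CH2Cl2, −78 °C; Rochelle salt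
Reagents that add atoms: none
Why: 1,2-Reduction of the α,β-unsaturated ester by iBu2AlH at low temperature gives the E-allylic alcohol without touching the alkene or the allyl ethers.

Step 9
Reactants: 14 E-allylic alcohol
Product: 15 [(2S,3S)-3-[3,4-bis(allyloxy)phenyl]oxiran-2-yl]methanol
Conditions: Ti(OiPr)4 (10 mol%), L-(+)-diethyl tartrate (12 mol%), tBuOOH, 4 Å MS, CH2Cl2, −20 °C; NaOH/brine work-up
Reagents that add atoms: tert-butyl hydroperoxide, CC(C)(C)OO
Why: Sharpless asymmetric epoxidation; the titanium tartrate complex binds only the allylic alcohol, so the O-allyl alkenes are spared, and L-(+)-diethyl tartrate delivers oxygen to the face of the E-alkene that gives the (2S,3S) epoxide, which sets the future C7'' and C8''.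

Step 10
Reactants: 15 epoxy alcohol
Product: 16 (2S,3S)-2-[3,4-bis(allyloxy)phenyl]-3-[(trityloxy)methyl]oxirane
Conditions: TrCl, Et3N, DMAP (cat.), CH2Cl2, 0 °C to rt
Reagents that add atoms: trityl chloride, ClC(c1ccccc1)(c1ccccc1)c1ccccc1
Why: Tritylation of the primary alcohol under basic conditions installs a group that cannot migrate, prevents Payne rearrangement and shields the adjacent epoxide carbon in the next step.

Step 11
Reactants: 11 bromophenol; 16 trityl epoxide
Product: 17 (2S,3S)-3-{3-bromo-4-[(1R,2S)-1-[3,4-bis(allyloxy)phenyl]-2-hydroxy-3-(trityloxy)propoxy]phenyl}-2-[(trityloxy)methyl]-2,3-dihydro-1,4-benzodioxine-6-carbaldehyde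
Conditions: Cs2CO3, DMF, 70 °C
Reagents that add atoms: none
Why: SN2 opening of the epoxide by the caesium phenoxide of 11 at the benzylic carbon, which is activated by the electron-rich aryl group and remote from the bulky trityloxymethyl group, inverts C7'' and leaves C8'' as a secondary alcohol of unchanged configuration, the erythro arrangement needed for a cis ring.

Step 12
Reactants: 17 bromo alcohol
Product: 18 (2S,3S)-3-{(2R,3S)-2-[3,4-bis(allyloxy)phenyl]-3-[(trityloxy)methyl]-2,3-dihydro-1,4-benzodioxin-6-yl}-2-[(trityloxy)methyl]-2,3-dihydro-1,4-benzodioxine-6-carbaldehyde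
Conditions: CuI (10 mol%), 3,4,7,8-tetramethyl-1,10-phenanthroline (20 mol%), Cs2CO3, toluene, 110 °C
Reagents that add atoms: none
Why: Ullmann-type intramolecular C–O coupling of the secondary alcohol with the neighbouring aryl bromide closes the six-membered ring at the aryl carbon, so the C8''–O bond is never broken and retention there gives the cis-2,3-disubstituted dioxane.

Step 13
Reactants: 18 bis-dioxane aldehyde
Product: 19 (E)-3-[(2S,3S)-3-{(2R,3S)-2-[3,4-bis(allyloxy)phenyl]-3-[(trityloxy)methyl]-2,3-dihydro-1,4-benzodioxin-6-yl}-2-[(trityloxy)methyl]-2,3-dihydro-1,4-benzodioxin-6-yl]prop-2-enal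
Conditions: Ph3P=CHCHO (1.3 equiv), toluene, 85 °C
Reagents that add atoms: (triphenylphosphoranylidene)acetaldehyde, O=CC=P(c1ccccc1)(c1ccccc1)c1ccccc1
Why: Wittig olefination with the stabilised formylmethylene ylide gives the E-configured enal directly from the aromatic aldehyde.

Step 14
Reactants: 19 protected enal
Product: 20 (E)-3-[(2S,3S)-3-{(2R,3S)-2-[3,4-bis(allyloxy)phenyl]-3-(hydroxymethyl)-2,3-dihydro-1,4-benzodioxin-6-yl}-2-(hydroxymethyl)-2,3-dihydro-1,4-benzodioxin-6-yl]prop-2-enal
Conditions: AcOH–H2O–THF (3:1:1), 45 °C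
Reagents that add atoms: none
Why: Acid-catalysed SN1 cleavage of the two primary trityl ethers through the trityl cation proceeds in aqueous acetic acid, which is too mild to ionise the benzylic aryl ethers while the catechol is still allylated and does not affect the enal.

Step 15
Reactants: 20 bis-allyl diol
Product: 21 (E)-3-[(2S,3S)-3-[(2R,3S)-2-(3,4-dihydroxyphenyl)-3-(hydroxymethyl)-2,3-dihydro-1,4-benzodioxin-6-yl]-2-(hydroxymethyl)-2,3-dihydro-1,4-benzodioxin-6-yl]prop-2-enal (target)
Conditions: Pd(PPh3)4 (5 mol%), N-methylaniline, degassed THF, rt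
Reagents that add atoms: none
Why: Tsuji–Trost-type deallylation under neutral conditions; zerovalent palladium ionises the two aryl allyl ethers and the weakly basic N-methylaniline takes up the allyl groups, so no phenoxide para to C7'' persists and the cis dioxane should keep its configuration, while the enal and the primary alcohols are untouched.

Compound list
1 | 4-fluoro-3-hydroxybenzaldehyde | O=Cc1ccc(F)c(O)c1 | starting material
2 | 3-(allyloxy)-4-fluorobenzaldehyde | O=Cc1ccc(F)c(OCC=C)c1 | intermediate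
3 | 1-(allyloxy)-4-bromobenzene | C=CCOc1ccc(Br)cc1 | starting material
4 | (R)-trityl glycidyl ether, (2R)-2-[(triphenylmethoxy)methyl]oxirane | C(OC[C@H]1CO1)(c1ccccc1)(c1ccccc1)c1ccccc1 | starting material
5 | 4-allyloxyphenylmagnesium bromide | C=CCOc1ccc([Mg]Br)cc1 | intermediate (not isolated)
6 | (2R)-1-[4-(allyloxy)phenyl]-3-(trityloxy)propan-2-ol | O[C@@H](COC(c1ccccc1)(c1ccccc1)c1ccccc1)Cc1ccc(OCC=C)cc1 | intermediate
7 | 3-(allyloxy)-4-{[(2R)-1-[4-(allyloxy)phenyl]-3-(trityloxy)propan-2-yl]oxy}benzaldehyde | O=Cc1ccc(O[C@@H](COC(c2ccccc2)(c2ccccc2)c2ccccc2)Cc2ccc(OCC=C)cc2)c(OCC=C)c1 | intermediate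
8 | 3-hydroxy-4-{[(2R)-1-(4-hydroxyphenyl)-3-(trityloxy)propan-2-yl]oxy}benzaldehyde | O=Cc1ccc(O[C@@H](COC(c2ccccc2)(c2ccccc2)c2ccccc2)Cc2ccc(O)cc2)c(O)c1 | intermediate
9 | para-quinone methide, 3-hydroxy-4-{[(2R)-1-(4-oxocyclohexa-2,5-dien-1-ylidene)-3-(trityloxy)propan-2-yl]oxy}benzaldehyde | O=Cc1ccc(O[C@@H](COC(c2ccccc2)(c2ccccc2)c2ccccc2)C=C2C=CC(=O)C=C2)c(O)c1 | intermediate (not isolated)
10 | (2S,3S)-3-(4-hydroxyphenyl)-2-[(trityloxy)methyl]-2,3-dihydro-1,4-benzodioxine-6-carbaldehyde (trans) | O=Cc1ccc2c(c1)O[C@@H](c1ccc(O)cc1)[C@H](COC(c1ccccc1)(c1ccccc1)c1ccccc1)O2 | intermediate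
11 | (2S,3S)-3-(3-bromo-4-hydroxyphenyl)-2-[(trityloxy)methyl]-2,3-dihydro-1,4-benzodioxine-6-carbaldehyde | O=Cc1ccc2c(c1)O[C@@H](c1ccc(O)c(Br)c1)[C@H](COC(c1ccccc1)(c1ccccc1)c1ccccc1)O2 | intermediate
12 | ethyl caffeate, ethyl (E)-3-(3,4-dihydroxyphenyl)prop-2-enoate | CCOC(=O)/C=C/c1ccc(O)c(O)c1 | starting material
13 | ethyl (E)-3-[3,4-bis(allyloxy)phenyl]prop-2-enoate | CCOC(=O)/C=C/c1ccc(OCC=C)c(OCC=C)c1 | intermediate
14 | (E)-3-[3,4-bis(allyloxy)phenyl]prop-2-en-1-ol | OC/C=C/c1ccc(OCC=C)c(OCC=C)c1 | intermediate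
15 | [(2S,3S)-3-[3,4-bis(allyloxy)phenyl]oxiran-2-yl]methanol | OC[C@@H]1O[C@H]1c1ccc(OCC=C)c(OCC=C)c1 | intermediate
16 | (2S,3S)-2-[3,4-bis(allyloxy)phenyl]-3-[(trityloxy)methyl]oxirane | C(OC[C@@H]1O[C@H]1c1ccc(OCC=C)c(OCC=C)c1)(c1ccccc1)(c1ccccc1)c1ccccc1 | intermediate
17 | (2S,3S)-3-{3-bromo-4-[(1R,2S)-1-[3,4-bis(allyloxy)phenyl]-2-hydroxy-3-(trityloxy)propoxy]phenyl}-2-[(trityloxy)methyl]-2,3-dihydro-1,4-benzodioxine-6-carbaldehyde | O=Cc1ccc2c(c1)O[C@@H](c1ccc(O[C@H](c3ccc(OCC=C)c(OCC=C)c3)[C@@H](O)COC(c3ccccc3)(c3ccccc3)c3ccccc3)c(Br)c1)[C@H](COC(c1ccccc1)(c1ccccc1)c1ccccc1)O2 | intermediate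
18 | (2S,3S)-3-{(2R,3S)-2-[3,4-bis(allyloxy)phenyl]-3-[(trityloxy)methyl]-2,3-dihydro-1,4-benzodioxin-6-yl}-2-[(trityloxy)methyl]-2,3-dihydro-1,4-benzodioxine-6-carbaldehyde | O=Cc1ccc2c(c1)O[C@@H](c1ccc3c(c1)O[C@@H](COC(c1ccccc1)(c1ccccc1)c1ccccc1)[C@@H](c1ccc(OCC=C)c(OCC=C)c1)O3)[C@H](COC(c1ccccc1)(c1ccccc1)c1ccccc1)O2 | intermediate
19 | (E)-3-[(2S,3S)-3-{(2R,3S)-2-[3,4-bis(allyloxy)phenyl]-3-[(trityloxy)methyl]-2,3-dihydro-1,4-benzodioxin-6-yl}-2-[(trityloxy)methyl]-2,3-dihydro-1,4-benzodioxin-6-yl]prop-2-enal | O=C/C=C/c1ccc2c(c1)O[C@@H](c1ccc3c(c1)O[C@@H](COC(c1ccccc1)(c1ccccc1)c1ccccc1)[C@@H](c1ccc(OCC=C)c(OCC=C)c1)O3)[C@H](COC(c1ccccc1)(c1ccccc1)c1ccccc1)O2 | intermediate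
20 | (E)-3-[(2S,3S)-3-{(2R,3S)-2-[3,4-bis(allyloxy)phenyl]-3-(hydroxymethyl)-2,3-dihydro-1,4-benzodioxin-6-yl}-2-(hydroxymethyl)-2,3-dihydro-1,4-benzodioxin-6-yl]prop-2-enal | O=C/C=C/c1ccc2c(c1)O[C@@H](c1ccc3c(c1)O[C@@H](CO)[C@@H](c1ccc(OCC=C)c(OCC=C)c1)O3)[C@H](CO)O2 | intermediate
21 | (E)-3-[(2S,3S)-3-[(2R,3S)-2-(3,4-dihydroxyphenyl)-3-(hydroxymethyl)-2,3-dihydro-1,4-benzodioxin-6-yl]-2-(hydroxymethyl)-2,3-dihydro-1,4-benzodioxin-6-yl]prop-2-enal | O=C/C=C/c1ccc2c(c1)O[C@@H](c1ccc3c(c1)O[C@@H](CO)[C@@H](c1ccc(O)c(O)c1)O3)[C@H](CO)O2 | target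

Total step count: 15.
Longest linear sequence: 10 steps (steps 2, 3, 4, 5, 6, 11, 12, 13, 14, 15, from 3 and 4 to 21).

Steps most likely to fail

Step 5. The unhindered ring B phenol may couple through phenoxy radicals, quinone methide 9 may tautomerise to the aryl enol ether with loss of the C8' configuration, or the product may be oxidised a second time at C7'. The fallback brings C7' in already oxygenated and uses only known reactions; it sets out from 1 and returns at 10. 4-(Allyloxy)benzaldehyde F1 would be homologated with Ph3P=CHCO2Et to ethyl (E)-3-[4-(allyloxy)phenyl]prop-2-enoate F2, reduced with iBu2AlH to (E)-3-[4-(allyloxy)phenyl]prop-2-en-1-ol F3, epoxidised under Sharpless conditions with L-(+)-diethyl tartrate to [(2S,3S)-3-[4-(allyloxy)phenyl]oxiran-2-yl]methanol F4 and tritylated to (2S,3S)-2-[4-(allyloxy)phenyl]-3-[(trityloxy)methyl]oxirane F5. The caesium phenoxide of 1 (Cs2CO3, DMF, 70 °C) would open F5 at the benzylic carbon with inversion to 3-{[(1R,2S)-1-[4-(allyloxy)phenyl]-2-hydroxy-3-(trityloxy)propyl]oxy}-4-fluorobenzaldehyde F6 (not isolated), whose alkoxide displaces the fluoride para to the formyl group in the same flask and gives the cis dioxane (2S,3R)-3-[4-(allyloxy)phenyl]-2-[(trityloxy)methyl]-2,3-dihydro-1,4-benzodioxine-6-carbaldehyde F7. Deallylation with Pd(PPh3)4 and morpholine would give the cis phenol (2S,3R)-3-(4-hydroxyphenyl)-2-[(trityloxy)methyl]-2,3-dihydro-1,4-benzodioxine-6-carbaldehyde F8. Warming F8 with K2CO3 in DMF should epimerise C7' through the same quinone methide 9 by retro-oxa-Michael and oxa-Michael addition, to settle on the more stable trans isomer 10.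

Step 11. The electron-rich epoxide may ionise, so that the substitution loses its stereospecificity at C7'', or it may rearrange while the hindered, weakly nucleophilic bromophenoxide reacts slowly. The fallback makes the same bond on the unprotected epoxy alcohol by titanium-chelate delivery; it sets out from 11 and 15 and returns at 17. Phenol 11 and epoxy alcohol 15 would be combined with Ti(OiPr)4 in CH2Cl2 at rt, where the titanium alkoxide of the epoxy alcohol directs the bound phenoxide to the benzylic C3 with inversion. This should give the diol (2S,3S)-3-{3-bromo-4-[(1R,2S)-1-[3,4-bis(allyloxy)phenyl]-2,3-dihydroxypropoxy]phenyl}-2-[(trityloxy)methyl]-2,3-dihydro-1,4-benzodioxine-6-carbaldehyde F9. Selective tritylation of its primary hydroxyl (TrCl, pyridine, rt) would return to 17.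

Step 3. The hindered secondary alkoxide may add to the formyl group or transfer hydride to it faster than it displaces fluoride at the alkoxy-deactivated carbon. The fallback forms the C8'–O bond at the alkyl carbon with inversion instead of at the aryl carbon; it sets out from 2 and 5 and returns at 7. Grignard reagent 5 would open (S)-trityl glycidyl ether F10 as in step 2 to give (2S)-1-[4-(allyloxy)phenyl]-3-(trityloxy)propan-2-ol F11. The fluoride of 2 would be exchanged for hydroxyl with 2-(methylsulfonyl)ethanol and NaH in DMF through 3-(allyloxy)-4-[2-(methylsulfonyl)ethoxy]benzaldehyde F12 (not isolated), which eliminates to 3-(allyloxy)-4-hydroxybenzaldehyde F13. A Mitsunobu reaction of F11 with F13 (PPh3, DIAD, toluene, 0 °C to rt) would invert the carbinol centre and give 7.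

Further compounds
F1 | step 5 | 4-(allyloxy)benzaldehyde | O=Cc1ccc(OCC=C)cc1
F2 | step 5 | ethyl (E)-3-[4-(allyloxy)phenyl]prop-2-enoate | CCOC(=O)/C=C/c1ccc(OCC=C)cc1
F3 | step 5 | (E)-3-[4-(allyloxy)phenyl]prop-2-en-1-ol | OC/C=C/c1ccc(OCC=C)cc1
F4 | step 5 | [(2S,3S)-3-[4-(allyloxy)phenyl]oxiran-2-yl]methanol | OC[C@@H]1O[C@H]1c1ccc(OCC=C)cc1
F5 | step 5 | (2S,3S)-2-[4-(allyloxy)phenyl]-3-[(trityloxy)methyl]oxirane | C(OC[C@@H]1O[C@H]1c1ccc(OCC=C)cc1)(c1ccccc1)(c1ccccc1)c1ccccc1
F6 | step 5 | 3-{[(1R,2S)-1-[4-(allyloxy)phenyl]-2-hydroxy-3-(trityloxy)propyl]oxy}-4-fluorobenzaldehyde | O=Cc1ccc(F)c(O[C@H](c2ccc(OCC=C)cc2)[C@@H](O)COC(c2ccccc2)(c2ccccc2)c2ccccc2)c1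
F7 | step 5 | (2S,3R)-3-[4-(allyloxy)phenyl]-2-[(trityloxy)methyl]-2,3-dihydro-1,4-benzodioxine-6-carbaldehyde (cis) | O=Cc1ccc2c(c1)O[C@H](c1ccc(OCC=C)cc1)[C@H](COC(c1ccccc1)(c1ccccc1)c1ccccc1)O2
F8 | step 5 | (2S,3R)-3-(4-hydroxyphenyl)-2-[(trityloxy)methyl]-2,3-dihydro-1,4-benzodioxine-6-carbaldehyde (cis) | O=Cc1ccc2c(c1)O[C@H](c1ccc(O)cc1)[C@H](COC(c1ccccc1)(c1ccccc1)c1ccccc1)O2
F9 | step 11 | (2S,3S)-3-{3-bromo-4-[(1R,2S)-1-[3,4-bis(allyloxy)phenyl]-2,3-dihydroxypropoxy]phenyl}-2-[(trityloxy)methyl]-2,3-dihydro-1,4-benzodioxine-6-carbaldehyde | O=Cc1ccc2c(c1)O[C@@H](c1ccc(O[C@H](c3ccc(OCC=C)c(OCC=C)c3)[C@@H](O)CO)c(Br)c1)[C@H](COC(c1ccccc1)(c1ccccc1)c1ccccc1)O2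
F10 | step 3 | (S)-trityl glycidyl ether, (2S)-2-[(triphenylmethoxy)methyl]oxirane | C(OC[C@@H]1CO1)(c1ccccc1)(c1ccccc1)c1ccccc1
F11 | step 3 | (2S)-1-[4-(allyloxy)phenyl]-3-(trityloxy)propan-2-ol | O[C@H](COC(c1ccccc1)(c1ccccc1)c1ccccc1)Cc1ccc(OCC=C)cc1
F12 | step 3 | 3-(allyloxy)-4-[2-(methylsulfonyl)ethoxy]benzaldehyde | O=Cc1ccc(OCCS(C)(=O)=O)c(OCC=C)c1
F13 | step 3 | 3-(allyloxy)-4-hydroxybenzaldehyde | O=Cc1ccc(O)c(OCC=C)c1
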